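Abbreviations used in names: Piv = 2,2-dimethylpropanoyl, TIPS = tri(propan-2-yl)silyl, TBS = tert-butyl(dimethyl)silyl, TES = triethylsilyl. Atom labels follow the oxolane numbering of the target: O1, C2 to C5 in the ring, C6 the ketone carbon on C3, C7 the carbinol carbon on C4.

## Structural features

The target is a 2,3,4,5-tetrasubstituted oxolane in which every ring carbon is stereogenic; a fifth stereocentre sits on the exocyclic carbinol C7, so five stereocentres are contiguous along C2–C3–C4(–C7)–C5. C2 carries a 4-hydroxyphenyl ring, C3 the 2,4-dihydroxybenzoyl group (C6), C4 the hydroxy(4-hydroxyphenyl)methyl group (C7) and C5 a 2,4-dihydroxyphenyl ring. C2/C3 are trans, C3/C4 cis and C4/C5 cis, so the resorcinol ring at C5 stands on the crowded face next to the C7 side chain, the thermodynamically less favourable position. The C3–C4 bond joins two ArC(O)–CH–CH(O)Ar halves that differ only in the oxidation level at C5 and in which oxygen closes the ring, a hidden twofold symmetry. Fragile points are the three benzylic C–O bonds (C2–O1, C5–O1, C7–OH), each ortho or para to a free phenol and so open to quinone methide ionisation. The beta-alkoxy ketone C6(=O)–C3–C2–O1 can epimerise at C3 or eliminate O1 under base, and the gamma-hydroxy ketone can close to a hemiketal. The real difficulty is the all-cis C3–C4–C5 array with the C5 aryl in its unfavourable position, together with telling two nearly identical halves apart. The key step exploits the fact that C5 and C7 are both benzylic, both oxygen-bearing and both bonded to C4: this is the 1,3-dioxygenation pattern left when a 1,2-diarylcyclopropane C5–C4–C7 is cleaved at C5–C7, with O1 supplied by the C2 hydroxyl and the C7 oxygen by a C6 carboxyl, so that the oxolane and a C6–O–C7 gamma-lactone form together.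

## Logic of the disconnections

28 from 27. Bonds cut: the six aryl O–Si bonds. Reason: the free phenols are what makes C2, C5 and C7 ionisable and the ketone base-sensitive, so they are unmasked in the last operation only. Gain: every earlier compound is non-acidic and tolerates organolithium reagents. Demand: a fluoride source buffered to near neutrality.

27 from 22 and 24. Bond cut: C6–C(aryl). Reason: the lactone carbonyl of 22 is an acyl donor that stops at the ketone level (through 26) and sets the C7 hydroxyl free in the same event, so no redox adjustment is needed. Gain: the fourth ring arrives as 25, made from 24, and the problem shrinks to a bicyclic lactone. Demand: silyl ethers only on the phenols, −78 °C, and addition faster than deprotonation at C3.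

22 from 20 through 21. Bonds changed: three aryl O–acyl bonds for O–Si bonds. Reason: step 11 needs electron-poor rings at C2 and C5, step 15 tolerates no ester. Gain: none in the skeleton; these two steps are the price of the key step. Demand: ester removal that leaves the silyl ether on the C7 ring untouched, since a free phenol para to the C7–O acyl bond would expel the carboxylate; this is why that ring carries the more robust triisopropylsilyl group.

20 from 18 (key). Bonds cut: O1–C5 and O–C7; bond restored: C5–C7. Reason: the 1,3-dioxygenated C5–C4–C7 unit is the retron of an oxidative cyclopropane opening. Gain: two rings and two stereocentres vanish, and the hard C4/C5-cis relation is stored as a cis relation on a cyclopropane. Demand: invertive attack at C5, the hole and later the radical on the C7 side, the hydroxyl acting before the carboxyl. Descriptor bookkeeping: 18 is (2R,3R) with a (1R,2R,3R)-cyclopropane; inversion at C5 and capture at C7 give 20 with C2 R, C3 R, C4 S, C5 R, C7 R, which is the (2R,3R,4R,5R),(7R) array of 28 (C4 changes letter only because the ranking of its neighbours changes). No descriptor needed correction; what needed correction is listed in the next two paragraphs.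

18 from 17, and 17 from 14 and 15. Bonds cut: C6–N, then C2–C3 (aldol). Reason: an auxiliary-controlled syn aldol sets C2 and C3 with known sense, and the syn relation becomes C2/C3-trans in the ring. Gain: the C2 aryl is split off as 15. Demand: removal of the auxiliary without loss of aryl esters. Hydroperoxide cleavage of an oxazolidinone would strip aryl pivalates, so the activated thiazolidinethione is used, which leaves with one equivalent of hydroxide.

14 from 13, 13 from 11, 11 from 5 and 8. Bonds cut: the amide bond, then C4–C7 and C5–C7 (carbene plus alkene). Reason: the required triad (C5 aryl cis to the chain, C7 aryl trans to both) is what anti addition of an aryl carbene to a cis alkene gives. The opposite pairing, the C5 aryl as carbene on an E alkene, would have to place the incoming aryl cis to the chain against its innate preference. Gain: the cyclopropane comes from two aldehydes. Demand: Z geometry in 5 and a stereospecific, anti-selective carbene transfer. C6 stays masked as an acetal until after step 5, because a free acid and a thione both react with carbenes. No reliable catalyst control of absolute configuration exists for this alkene class, so 11 to 13 are racemic and are resolved at 14 through the auxiliary that step 9 needs anyway.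

5 from 2 and 3; 2 from 1; 8 from 7 from 6; 15 from 6; 24 from 23. Bonds cut: C4=C5 (Wittig, through 4) and simple O-acyl, O-silyl and C=N bonds. Reason and gain: all carbon comes from three hydroxybenzaldehyde or resorcinol units and one three-carbon phosphonium salt. Demand: a lithium-free, non-stabilised ylide for Z selectivity.

## Other disconnections considered

Alternative 1: The cut is C2–C3 and C4–C7, both aldol bonds, leaving the symmetrical diketone 1,4-bis[2,4-bis(allyloxy)phenyl]butane-1,4-dione A1 and two molecules of an O-allyl 4-hydroxybenzaldehyde. The forward key step is double enolisation of A1 to its bis(boron enolate) and addition to two aldehyde molecules, giving the C2-symmetric syn,syn bis-aldol A2 with C2, C3, C4 and C7 set and no ring closed. One hydroxyl would then close on the distal ketone and the oxocarbenium ion would be reduced to set C5. In its favour: it uses the hidden symmetry fully, either hydroxyl may cyclise because both lead to the same compound, one protecting group type serves throughout, and no late organolithium meets a base-sensitive lactone. Against it here: one chiral boron reagent must control the absolute sense of two aldols on a doubly enolised 1,4-diketone, and reductive etherification must stop after one ring, since a second closure gives a furofuran. C5 would also rest on kinetic hydride delivery under a Lewis acid that can ionise the electron-rich benzylic carbinols, and the beta-hydroxy ketones can undergo retro-aldol cleavage. Comparison: on step economy it is clearly better (about six steps), and on precedent of the individual reactions it is better, all of them being closed-shell and known. It is equal in how C2/C3 are set (a syn aldol). The chosen plan is stronger in the certainty of C5 (inversion rather than face selection) and in differentiating the two halves.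

Alternative 2: The cut is C3–C4 and O1–C2. Rh2(OAc)4 (divalent rhodium) would turn 3-diazo-7-(TBSO)chromane-2,4-dione A3 into a carbenoid that bonds its carbon (C4) to C3 of the (E)-alkene A4 and closes the ketone oxygen onto benzylic C2, giving the trans-dihydrofurocoumarin A5. In its favour: it is convergent, the resorcinol ring arrives with its ortho oxygen and with C5, C4 and C7 as a cheap coumarin, the C2/C3-trans relation follows from the alkene, and this annulation is an established carbenoid reaction with styrene-type alkenes. Against it here: C4 and C5 are sp2 in A5, so three stereocentres (C4, C5, C7) must be made afterwards. That means reducing a tetrasubstituted, conjugated enol ether and a ketone beside benzylic C–O bonds that invite hydrogenolysis. Face control in the annulation rests on a single allylic silyloxy centre that is later oxidised away, and C6 and C7 both need redox adjustment. Comparison: it is better in precedent of its key step and equal or better in convergence. It is weaker in stereocontrol at C4, C5 and C7 and in redox economy; the step count would be about equal.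

Alternative 3: The cut is C2–C3 and C4–C5. Rh2(OAc)4 would decompose an aryldiazomethane, an aromatic aldehyde would capture the carbene through oxygen, and the carbonyl ylide would add across C3=C4 of the butenolide (R)-5-[4-(TBSO)phenyl]furan-2(5H)-one A6 to give A7, the same bicyclic lactone as 20 apart from one protecting group. In its favour: three components give the oxolane in one step, the C7 aryl of A6 should direct addition to the opposite face (cis fusion, exo C7 aryl), and no radical-cation step dictates the protecting groups, so silyl ethers could be used from the start. Against it here: non-stabilised diaryl carbonyl ylides close to epoxides, add to a second aldehyde or lose out to carbene dimerisation, and a butenolide is a modest dipolarophile. The two ylide termini are electronically alike, so which aryl ends at C2 and which at C5 is uncontrolled. The target needs the 2,5-trans diaryl arrangement (C2 aryl exo, C5 aryl endo), whereas the extended ylide geometry leads to 2,5-cis. Comparison: it is better in convergence and step economy and equal in the lactone-opening endgame. It is weaker in regiocontrol and in the C2/C5 relation, which the chosen plan fixes by an aldol and by inversion.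

Key step: step 11

Remark on the chemistry: 27 and 28 are written as open gamma-hydroxy ketones; a ring-chain equilibrium with the five-membered hemiketal would not change steps 15 and 16, because the 2-hydroxyaryl ketone freed in step 16 is held open by its internal hydrogen bond.

## Steps

Step 1
Reactants: 1 2,4-dihydroxybenzaldehyde
Product: 2 4-formyl-1,3-phenylene bis(2,2-dimethylpropanoate)
Conditions: t-BuCOCl (2.4 equiv), Et3N, DMAP (cat.), CH2Cl2, 0 °C to rt
Reagents that add atoms: pivaloyl chloride, CC(C)(C)C(Cl)=O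
Why: DMAP-catalysed acylation of both phenols; the hydrogen-bonded 2-hydroxyl reacts more slowly and is driven by excess acyl chloride. The two esters make this ring electron-poor for step 11.

Step 2
Reactants: 2 4-formyl-1,3-phenylene bis(2,2-dimethylpropanoate); 3 [2-(1,3-dioxolan-2-yl)ethyl]triphenylphosphonium bromide
Product: 5 4-[(1Z)-3-(1,3-dioxolan-2-yl)prop-1-en-1-yl]-1,3-phenylene bis(2,2-dimethylpropanoate), via phosphonium ylide 4 (not isolated)
Conditions: NaN(SiMe3)2 (1.0 equiv), THF, 0 °C; then 2, −78 °C to rt; AgNO3-impregnated silica if the E isomer must be removed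
Reagents that add atoms: none
Why: Wittig reaction of a non-stabilised ylide under lithium-free conditions, which should give mainly the Z alkene through the kinetically formed cis-oxaphosphetane; the aldehyde reacts far faster than the aryl esters at −78 °C. The Z geometry later places the resorcinol ring cis to the side chain, and the acetal carries C6 in a form inert to carbenes.

Step 3
Reactants: 6 4-hydroxybenzaldehyde
Product: 7 4-(TIPSO)benzaldehyde
Conditions: i-Pr3SiCl, imidazole, DMF, rt
Reagents that add atoms: chlorotri(propan-2-yl)silane, CC(C)[Si](Cl)(C(C)C)C(C)C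
Why: Silylation of the phenol. The bulky silyl group is chosen because it must survive acetate at the radical-cation stage of step 11 and carbonate methanolysis in step 12.

Step 4
Reactants: 7 4-(TIPSO)benzaldehyde
Product: 8 4-methyl-N'-[(E)-{4-(TIPSO)phenyl}methylidene]benzenesulfonohydrazide
Conditions: TsNHNH2, MeOH, rt
Reagents that add atoms: 4-methylbenzenesulfonohydrazide, Cc1ccc(cc1)S(=O)(=O)NN
Why: Condensation to the N-tosylhydrazone, the storable precursor of the aryldiazomethane.

Step 5
Reactants: 5 4-[(1Z)-3-(1,3-dioxolan-2-yl)prop-1-en-1-yl]-1,3-phenylene bis(2,2-dimethylpropanoate); 8 4-methyl-N'-[(E)-{4-(TIPSO)phenyl}methylidene]benzenesulfonohydrazide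
Product: 11 rac-2-{[(1R,2R,3R)-2-[2,4-bis(PivO)phenyl]-3-[4-(TIPSO)phenyl]cyclopropyl]methyl}-1,3-dioxolane, via hydrazone sodium salt 9 (not isolated), via aryldiazomethane 10 (not isolated)
Conditions: NaOMe (1.0 equiv), MeOH, rt, evaporate; then Fe(TPP)Cl (2 mol%), BnEt3NCl (10 mol%), toluene, 40 °C, salt of 8 in excess, added in portions
Reagents that add atoms: none
Why: Bamford–Stevens generation of the aryldiazomethane in the flask and iron-porphyrin carbene transfer (cyclopropanation); the iron is charged in the trivalent state and reduced by the diazo compound to the divalent state that carries the carbene. Addition is stereospecific for the alkene, so resorcinol ring and CH2 chain stay cis, and the carbene aryl should add anti to both because the alkene must approach the porphyrin-bound carbene with its substituents turned away from macrocycle and carbene aryl. Absolute configuration is not controlled: 11 is racemic and is resolved in step 7.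

Step 6
Reactants: 11 rac-2-{[(1R,2R,3R)-2-[2,4-bis(PivO)phenyl]-3-[4-(TIPSO)phenyl]cyclopropyl]methyl}-1,3-dioxolane
Product: 13 rac-2-[(1R,2R,3R)-2-[2,4-bis(PivO)phenyl]-3-[4-(TIPSO)phenyl]cyclopropyl]acetic acid, via cyclopropylacetaldehyde 12 (not isolated)
Conditions: TsOH·H2O (cat.), acetone–H2O, 50 °C; then NaClO2, NaH2PO4, 2-methylbut-2-ene, t-BuOH–H2O, 0 °C to rt
Reagents that add atoms: water, O; sodium chlorite, [Na+].[O-]Cl=O
Why: Acetal hydrolysis followed by Pinnick oxidation of the crude aldehyde; both are acidic to neutral, so aryl pivalates and the aryl silyl ether stay. The carbonyl is insulated from the ring by a CH2 group, so the cyclopropane is not of the donor–acceptor type and its stereocentres are not at risk.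

Step 7
Reactants: 13 rac-2-[(1R,2R,3R)-2-[2,4-bis(PivO)phenyl]-3-[4-(TIPSO)phenyl]cyclopropyl]acetic acid
Product: 14 (4R)-4-benzyl-3-{2-[(1R,2R,3R)-2-[2,4-bis(PivO)phenyl]-3-[4-(TIPSO)phenyl]cyclopropyl]acetyl}-1,3-thiazolidine-2-thione
Conditions: (R)-4-benzyl-1,3-thiazolidine-2-thione, EDC·HCl, DMAP (cat.), CH2Cl2, 0 °C to rt; separation of the two diastereomers (chromatography or crystallisation), assignment by X-ray analysis
Reagents that add atoms: (R)-4-benzyl-1,3-thiazolidine-2-thione, S=C1N[C@H](Cc2ccccc2)CS1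
Why: Steglich-type N-acylation without strong base. Racemic acid and enantiopure auxiliary must give two diastereomeric thioimides in equal amounts, and their separation fixes the absolute configuration of C4, C5 and C7 (a resolution through the auxiliary that step 9 needs anyway). The thione is introduced only now because it would trap the carbene of step 5.

Step 8
Reactants: 6 4-hydroxybenzaldehyde
Product: 15 4-formylphenyl 2,2-dimethylpropanoate
Conditions: t-BuCOCl, Et3N, DMAP (cat.), CH2Cl2, 0 °C to rt
Reagents that add atoms: pivaloyl chloride, CC(C)(C)C(Cl)=O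
Why: Acylation of the phenol. The ester keeps the future C2 aryl electron-poor, so it is not oxidised in step 11.

Step 9
Reactants: 14 (4R)-4-benzyl-3-{2-[(1R,2R,3R)-2-[2,4-bis(PivO)phenyl]-3-[4-(TIPSO)phenyl]cyclopropyl]acetyl}-1,3-thiazolidine-2-thione; 15 4-formylphenyl 2,2-dimethylpropanoate
Product: 17 (4R)-4-benzyl-3-{(2R,3R)-2-[(1R,2R,3R)-2-[2,4-bis(PivO)phenyl]-3-[4-(TIPSO)phenyl]cyclopropyl]-3-hydroxy-3-[4-(PivO)phenyl]propanoyl}-1,3-thiazolidine-2-thione, via chlorotitanium enolate 16 (not isolated)
Conditions: TiCl4 (1.05 equiv), i-Pr2NEt (1.1 equiv), N-methylpyrrolidin-2-one (1.1 equiv), CH2Cl2, 0 °C; then 15, −78 to 0 °C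
Reagents that add atoms: none
Why: Auxiliary-controlled titanium enolate aldol in the Evans-syn mode: soft enolisation gives the Z enolate, which adds through a closed, non-chelated Zimmerman–Traxler chair on the face away from the benzyl group. The (R)-auxiliary sets C3 and C2 as (R,R), syn, and should override the more remote cyclopropane stereocentres.

Step 10
Reactants: 17 (4R)-4-benzyl-3-{(2R,3R)-2-[(1R,2R,3R)-2-[2,4-bis(PivO)phenyl]-3-[4-(TIPSO)phenyl]cyclopropyl]-3-hydroxy-3-[4-(PivO)phenyl]propanoyl}-1,3-thiazolidine-2-thione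
Product: 18 (2R,3R)-2-[(1R,2R,3R)-2-[2,4-bis(PivO)phenyl]-3-[4-(TIPSO)phenyl]cyclopropyl]-3-hydroxy-3-[4-(PivO)phenyl]propanoic acid
Conditions: LiOH·H2O (1.2 equiv), THF–H2O (4:1), 0 °C, short contact; then 1 M HCl to pH 3
Reagents that add atoms: lithium hydroxide, [Li+].[OH-]
Why: Hydrolysis of an activated amide: the N-acylthiazolidinethione should be cleaved by near-stoichiometric hydroxide much faster than the hindered aryl pivalates. Short contact at 0 °C should leave C2 and C3 untouched (no retro-aldol, no epimerisation).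

Step 11
Reactants: 18 (2R,3R)-2-[(1R,2R,3R)-2-[2,4-bis(PivO)phenyl]-3-[4-(TIPSO)phenyl]cyclopropyl]-3-hydroxy-3-[4-(PivO)phenyl]propanoic acid
Product: 20 (3R,3aS,4R,6R,6aR)-4-[2,4-bis(PivO)phenyl]-6-[4-(PivO)phenyl]-3-[4-(TIPSO)phenyl]tetrahydro-1H,3H-furo[3,4-c]furan-1-one, via C7 benzylic radical 19 (not isolated)
Conditions: 9-mesityl-10-methylacridinium tetrafluoroborate (5 mol%), Cu(OAc)2 (2.2 equiv), MeCN–AcOH (9:1), 450 nm LEDs, rt, argon
Reagents that add atoms: none
Why: Proposed new method: the excited acridinium oxidises only the 4-silyloxyphenyl ring of 18 (the pivaloyloxy rings are too electron-poor), giving an arylcyclopropane radical cation whose C5–C7 bond is a weakened one-electron bond with the hole on the C7 aryl. The C2 hydroxyl then displaces C7 from C5 by backside attack in the plane of the three-membered ring (three-electron SN2), closing the oxolane in the endo sense used for three-membered-ring openings (the ring bond C4–C5 enters the new ring, the breaking bond C5–C7 lies outside it); this inverts C5 and turns the cis relation of resorcinol ring and chain into the C4/C5-cis oxolane. The C7 benzylic radical 19 is oxidised by Cu(OAc)2 (divalent copper, which ends as monovalent copper) to the 4-silyloxybenzyl cation or its organocopper equivalent, which the C6 carboxyl captures by 5-exo-trig closure to the gamma-lactone, and a second equivalent of Cu(OAc)2 returns the acridine radical to the acridinium. C7 is set in this closure: the carboxyl is held cis to C7 on C3, so the fusion must be cis, and the aryl should turn to the convex face. The closest known reaction types are the photoredox and electrochemical 1,3-oxyfunctionalisation and 1,3-dioxygenation of arylcyclopropanes by external oxygen nucleophiles, which open the ring with inversion at the attacked carbon, and the copper-mediated oxidation of benzylic radicals with lactonisation known from carbo-lactonisation of alkenoic acids. Three selectivities are needed: oxidation of one arene only and attack at C5 rather than C7, both secured by the ester and silyl ether pattern, which puts hole and later radical on the C7 side. The third is the hydroxyl rather than the carboxyl as first nucleophile, for which acetic acid as cosolvent keeps the acid un-ionised, a neutral carboxyl being a far poorer nucleophile than an alcohol. Fidelity at C5 requires that ring opening stays concerted with attack.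

Step 12
Reactants: 20 (3R,3aS,4R,6R,6aR)-4-[2,4-bis(PivO)phenyl]-6-[4-(PivO)phenyl]-3-[4-(TIPSO)phenyl]tetrahydro-1H,3H-furo[3,4-c]furan-1-one
Product: 21 (3R,3aS,4R,6R,6aR)-4-(2,4-dihydroxyphenyl)-6-(4-hydroxyphenyl)-3-[4-(TIPSO)phenyl]tetrahydro-1H,3H-furo[3,4-c]furan-1-one
Conditions: K2CO3, MeOH–THF, 0 °C to rt; then AcOH
Reagents that add atoms: none
Why: Carbonate-catalysed methanolysis of the three aryl pivalates; the aryl triisopropylsilyl ether should survive, which matters because a free phenoxide para to the C7–O acyl bond would expel the carboxylate. Acidification recloses any lactone opened by methanol; the cis-fused lactone cannot epimerise at C3 while closed.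

Step 13
Reactants: 21 (3R,3aS,4R,6R,6aR)-4-(2,4-dihydroxyphenyl)-6-(4-hydroxyphenyl)-3-[4-(TIPSO)phenyl]tetrahydro-1H,3H-furo[3,4-c]furan-1-one
Product: 22 (3R,3aS,4R,6R,6aR)-4-[2,4-bis(TBSO)phenyl]-6-[4-(TBSO)phenyl]-3-[4-(TIPSO)phenyl]tetrahydro-1H,3H-furo[3,4-c]furan-1-one
Conditions: t-BuMe2SiCl, imidazole, DMF, rt
Reagents that add atoms: tert-butyl(chloro)dimethylsilane, CC(C)(C)[Si](C)(C)Cl
Why: Silylation of the three phenols gives a lactone with no acidic proton and no electrophile other than the lactone carbonyl, as step 15 requires.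

Step 14
Reactants: 23 4-bromobenzene-1,3-diol
Product: 24 1-bromo-2,4-bis(TBSO)benzene
Conditions: t-BuMe2SiCl, imidazole, DMF, rt
Reagents that add atoms: tert-butyl(chloro)dimethylsilane, CC(C)(C)[Si](C)(C)Cl
Why: Silylation of both phenols; the same silyl group as in 22 allows one final deprotection.

Step 15
Reactants: 22 (3R,3aS,4R,6R,6aR)-4-[2,4-bis(TBSO)phenyl]-6-[4-(TBSO)phenyl]-3-[4-(TIPSO)phenyl]tetrahydro-1H,3H-furo[3,4-c]furan-1-one; 24 1-bromo-2,4-bis(TBSO)benzene
Product: 27 [(2R,3R,4R,5R)-5-[2,4-bis(TBSO)phenyl]-2-[4-(TBSO)phenyl]-4-[(R)-hydroxy{4-(TIPSO)phenyl}methyl]oxolan-3-yl][2,4-bis(TBSO)phenyl]methanone, via aryllithium 25 (not isolated), via lithium lactolate 26 (not isolated)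
Conditions: 24 (1.5 equiv), n-BuLi (1.45 equiv), THF, −78 °C; then 22, −78 °C; AcOH in THF, −78 °C
Reagents that add atoms: none
Why: Bromine–lithium exchange and addition of the aryllithium to the lactone; the tetrahedral lithium lactolate 26 should persist at −78 °C, so the ketone appears only on the cold quench and is not attacked a second time. No stereocentre is formed; C3 keeps its configuration provided addition outruns deprotonation.

Step 16
Reactants: 27 [(2R,3R,4R,5R)-5-[2,4-bis(TBSO)phenyl]-2-[4-(TBSO)phenyl]-4-[(R)-hydroxy{4-(TIPSO)phenyl}methyl]oxolan-3-yl][2,4-bis(TBSO)phenyl]methanone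
Product: 28 [(2R,3R,4R,5R)-5-(2,4-dihydroxyphenyl)-2-(4-hydroxyphenyl)-4-[(R)-hydroxy(4-hydroxyphenyl)methyl]oxolan-3-yl](2,4-dihydroxyphenyl)methanone (CNP0244141.1)
Conditions: Bu4NF, AcOH (1:1), THF, 0 °C to rt
Reagents that add atoms: none
Why: Fluoride cleavage of all six aryl silyl ethers; the acetic acid buffer keeps the medium near neutral, so the beta-alkoxy ketone is not enolised and the hydroxybenzylic C–O bonds are not ionised.

## Compound list

1 | 2,4-dihydroxybenzaldehyde | O=Cc1ccc(O)cc1O | starting material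
2 | 4-formyl-1,3-phenylene bis(2,2-dimethylpropanoate) | O=Cc1ccc(OC(=O)C(C)(C)C)cc1OC(=O)C(C)(C)C | intermediate
3 | [2-(1,3-dioxolan-2-yl)ethyl]triphenylphosphonium bromide | [Br-].O1CCOC1CC[P+](c1ccccc1)(c1ccccc1)c1ccccc1 | starting material
4 | [2-(1,3-dioxolan-2-yl)ethylidene]triphenylphosphorane (ylide, not isolated) | O1CCOC1CC=P(c1ccccc1)(c1ccccc1)c1ccccc1 | intermediate
5 | 4-[(1Z)-3-(1,3-dioxolan-2-yl)prop-1-en-1-yl]-1,3-phenylene bis(2,2-dimethylpropanoate) | CC(C)(C)C(=O)Oc1ccc(/C=C\CC2OCCO2)c(OC(=O)C(C)(C)C)c1 | intermediate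
6 | 4-hydroxybenzaldehyde | O=Cc1ccc(O)cc1 | starting material
7 | 4-(TIPSO)benzaldehyde | O=Cc1ccc(O[Si](C(C)C)(C(C)C)C(C)C)cc1 | intermediate
8 | 4-methyl-N'-[(E)-{4-(TIPSO)phenyl}methylidene]benzenesulfonohydrazide | Cc1ccc(cc1)S(=O)(=O)N/N=C/c1ccc(O[Si](C(C)C)(C(C)C)C(C)C)cc1 | intermediate
9 | sodium salt of 8 (not isolated) | [Na+].Cc1ccc(cc1)S(=O)(=O)[N-]/N=C/c1ccc(O[Si](C(C)C)(C(C)C)C(C)C)cc1 | intermediate
10 | 1-(diazomethyl)-4-(TIPSO)benzene (not isolated) | [N-]=[N+]=Cc1ccc(O[Si](C(C)C)(C(C)C)C(C)C)cc1 | intermediate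
11 | rac-2-{[(1R,2R,3R)-2-[2,4-bis(PivO)phenyl]-3-[4-(TIPSO)phenyl]cyclopropyl]methyl}-1,3-dioxolane (racemate; the enantiomer carried on is drawn) | O1CCOC1C[C@H]2[C@@H](c3ccc(OC(=O)C(C)(C)C)cc3OC(=O)C(C)(C)C)[C@@H]2c2ccc(O[Si](C(C)C)(C(C)C)C(C)C)cc2 | intermediate
12 | rac-2-[(1R,2R,3R)-2-[2,4-bis(PivO)phenyl]-3-[4-(TIPSO)phenyl]cyclopropyl]acetaldehyde (not isolated; racemate, one enantiomer drawn) | O=CC[C@H]1[C@@H](c2ccc(OC(=O)C(C)(C)C)cc2OC(=O)C(C)(C)C)[C@@H]1c1ccc(O[Si](C(C)C)(C(C)C)C(C)C)cc1 | intermediate
13 | rac-2-[(1R,2R,3R)-2-[2,4-bis(PivO)phenyl]-3-[4-(TIPSO)phenyl]cyclopropyl]acetic acid (racemate, one enantiomer drawn) | OC(=O)C[C@H]1[C@@H](c2ccc(OC(=O)C(C)(C)C)cc2OC(=O)C(C)(C)C)[C@@H]1c1ccc(O[Si](C(C)C)(C(C)C)C(C)C)cc1 | intermediate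
14 | (4R)-4-benzyl-3-{2-[(1R,2R,3R)-2-[2,4-bis(PivO)phenyl]-3-[4-(TIPSO)phenyl]cyclopropyl]acetyl}-1,3-thiazolidine-2-thione | S=C1SC[C@@H](Cc2ccccc2)N1C(=O)C[C@H]1[C@@H](c2ccc(OC(=O)C(C)(C)C)cc2OC(=O)C(C)(C)C)[C@@H]1c1ccc(O[Si](C(C)C)(C(C)C)C(C)C)cc1 | intermediate
15 | 4-formylphenyl 2,2-dimethylpropanoate | O=Cc1ccc(OC(=O)C(C)(C)C)cc1 | intermediate
16 | trichlorotitanium (Z)-enolate of 14 (not isolated) | Cl[Ti](Cl)(Cl)O/C(=C\[C@H]1[C@@H](c2ccc(OC(=O)C(C)(C)C)cc2OC(=O)C(C)(C)C)[C@@H]1c1ccc(O[Si](C(C)C)(C(C)C)C(C)C)cc1)N1[C@H](Cc2ccccc2)CSC1=S | intermediate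
17 | (4R)-4-benzyl-3-{(2R,3R)-2-[(1R,2R,3R)-2-[2,4-bis(PivO)phenyl]-3-[4-(TIPSO)phenyl]cyclopropyl]-3-hydroxy-3-[4-(PivO)phenyl]propanoyl}-1,3-thiazolidine-2-thione | S=C1SC[C@@H](Cc2ccccc2)N1C(=O)[C@@H]([C@@H](O)c1ccc(OC(=O)C(C)(C)C)cc1)[C@H]1[C@@H](c2ccc(OC(=O)C(C)(C)C)cc2OC(=O)C(C)(C)C)[C@@H]1c1ccc(O[Si](C(C)C)(C(C)C)C(C)C)cc1 | intermediate
18 | (2R,3R)-2-[(1R,2R,3R)-2-[2,4-bis(PivO)phenyl]-3-[4-(TIPSO)phenyl]cyclopropyl]-3-hydroxy-3-[4-(PivO)phenyl]propanoic acid (precursor of the key step) | OC(=O)[C@@H]([C@@H](O)c1ccc(OC(=O)C(C)(C)C)cc1)[C@H]1[C@@H](c2ccc(OC(=O)C(C)(C)C)cc2OC(=O)C(C)(C)C)[C@@H]1c1ccc(O[Si](C(C)C)(C(C)C)C(C)C)cc1 | intermediate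
19 | (2R,3R,5R)-5-[2,4-bis(PivO)phenyl]-2-[4-(PivO)phenyl]-4-[{4-(TIPSO)phenyl}methyl]oxolane-3-carboxylic acid with the unpaired electron on the benzylic carbon C7, C4 as in 18 (not isolated) | OC(=O)[C@@H]1[C@H]([CH]c2ccc(O[Si](C(C)C)(C(C)C)C(C)C)cc2)[C@H](c2ccc(OC(=O)C(C)(C)C)cc2OC(=O)C(C)(C)C)O[C@H]1c1ccc(OC(=O)C(C)(C)C)cc1 | intermediate
20 | (3R,3aS,4R,6R,6aR)-4-[2,4-bis(PivO)phenyl]-6-[4-(PivO)phenyl]-3-[4-(TIPSO)phenyl]tetrahydro-1H,3H-furo[3,4-c]furan-1-one (product of the key step) | O=C1O[C@@H](c2ccc(O[Si](C(C)C)(C(C)C)C(C)C)cc2)[C@@H]2[C@H](c3ccc(OC(=O)C(C)(C)C)cc3OC(=O)C(C)(C)C)O[C@@H](c3ccc(OC(=O)C(C)(C)C)cc3)[C@H]12 | intermediate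
21 | (3R,3aS,4R,6R,6aR)-4-(2,4-dihydroxyphenyl)-6-(4-hydroxyphenyl)-3-[4-(TIPSO)phenyl]tetrahydro-1H,3H-furo[3,4-c]furan-1-one | O=C1O[C@@H](c2ccc(O[Si](C(C)C)(C(C)C)C(C)C)cc2)[C@@H]2[C@H](c3ccc(O)cc3O)O[C@@H](c3ccc(O)cc3)[C@H]12 | intermediate
22 | (3R,3aS,4R,6R,6aR)-4-[2,4-bis(TBSO)phenyl]-6-[4-(TBSO)phenyl]-3-[4-(TIPSO)phenyl]tetrahydro-1H,3H-furo[3,4-c]furan-1-one | O=C1O[C@@H](c2ccc(O[Si](C(C)C)(C(C)C)C(C)C)cc2)[C@@H]2[C@H](c3ccc(O[Si](C)(C)C(C)(C)C)cc3O[Si](C)(C)C(C)(C)C)O[C@@H](c3ccc(O[Si](C)(C)C(C)(C)C)cc3)[C@H]12 | intermediate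
23 | 4-bromobenzene-1,3-diol | Oc1ccc(Br)c(O)c1 | starting material
24 | 1-bromo-2,4-bis(TBSO)benzene | Brc1ccc(O[Si](C)(C)C(C)(C)C)cc1O[Si](C)(C)C(C)(C)C | intermediate
25 | [2,4-bis(TBSO)phenyl]lithium (not isolated) | [Li]c1ccc(O[Si](C)(C)C(C)(C)C)cc1O[Si](C)(C)C(C)(C)C | intermediate
26 | lithium lactolate from 22 and 25, configuration at the new hemiketal carbon C6 undefined (not isolated) | [Li]OC1(c2ccc(O[Si](C)(C)C(C)(C)C)cc2O[Si](C)(C)C(C)(C)C)O[C@@H](c2ccc(O[Si](C(C)C)(C(C)C)C(C)C)cc2)[C@@H]2[C@H](c3ccc(O[Si](C)(C)C(C)(C)C)cc3O[Si](C)(C)C(C)(C)C)O[C@@H](c3ccc(O[Si](C)(C)C(C)(C)C)cc3)[C@H]12 | intermediate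
27 | [(2R,3R,4R,5R)-5-[2,4-bis(TBSO)phenyl]-2-[4-(TBSO)phenyl]-4-[(R)-hydroxy{4-(TIPSO)phenyl}methyl]oxolan-3-yl][2,4-bis(TBSO)phenyl]methanone | O=C(c1ccc(O[Si](C)(C)C(C)(C)C)cc1O[Si](C)(C)C(C)(C)C)[C@@H]1[C@H]([C@@H](O)c2ccc(O[Si](C(C)C)(C(C)C)C(C)C)cc2)[C@H](c2ccc(O[Si](C)(C)C(C)(C)C)cc2O[Si](C)(C)C(C)(C)C)O[C@H]1c1ccc(O[Si](C)(C)C(C)(C)C)cc1 | intermediate
28 | [(2R,3R,4R,5R)-5-(2,4-dihydroxyphenyl)-2-(4-hydroxyphenyl)-4-[(R)-hydroxy(4-hydroxyphenyl)methyl]oxolan-3-yl](2,4-dihydroxyphenyl)methanone | O=C(c1ccc(O)cc1O)[C@@H]1[C@H]([C@@H](O)c2ccc(O)cc2)[C@H](c2ccc(O)cc2O)O[C@H]1c1ccc(O)cc1 | target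

## Step count and least certain steps

Total: 16 steps. Longest linear sequence: 12 steps (1, 2, 5, 6, 7, 9, 10, 11, 12, 13, 15, 16).

Step 11 (key step, proposed new method). Most likely to go wrong:
- the carboxyl, if partly ionised by acetate, captures C5 before the hydroxyl does and the two rings form in exchanged positions;
- ring opening runs ahead of attack, so that bond rotation in the opened radical cation erodes the inversion at C5;
- oxidative decarboxylation of the copper carboxylate, or fragmentation of the beta-hydroxy acid;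
- re-oxidation of the silyloxyaryl ring of the product, and loss of the silyl group from the radical cation.

The reason in each case is that the sequence rests on rate differences between two tethered nucleophiles and on a 5-membered transition state that has been shown only with external nucleophiles. Fallback with known reactions only, setting out from 24 and 6 and returning at 28 (the stepwise relative of alternative 1):
- 25, made from 24 as in step 15, is acylated twice by N,N'-dimethoxy-N,N'-dimethylbutanediamide (Weinreb ketone synthesis) to give 1,4-bis[2,4-bis(TBSO)phenyl]butane-1,4-dione F1.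
- 6 is silylated to 4-(TBSO)benzaldehyde F2.
- Mono-enolisation of F1 with diisopinocampheylboron triflate and i-Pr2NEt and addition to F2 (reagent-controlled syn aldol of a Z boron enolate) gives (2R)-1,4-bis[2,4-bis(TBSO)phenyl]-2-[(R)-hydroxy{4-(TBSO)phenyl}methyl]butane-1,4-dione F3.
- Et3SiOTf and 2,6-lutidine cap its hydroxyl as the triethylsilyl ether F4.
- A second aldol of the same kind at the other ketone with F2 gives the mono-silylated bis-aldol F5.
- BF3·OEt2 and Et3SiH at −78 °C close the free C2 hydroxyl on the C5 ketone and reduce the oxocarbenium ion from the face away from the C4 substituent (reductive cycloetherification), giving the oxolane F6, the all-TBS analogue of 27 with C7 as its triethylsilyl ether.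
- The conditions of step 16 then give 28.

This route gives up the cyclopropane and sets C5 by face selection instead of inversion.

Step 5. Most likely to go wrong: the carbene dimerises (azine, stilbene) faster than it adds to a hindered cis alkene whose aryl ring is twisted out of conjugation, and anti selectivity is incomplete. Any E isomer carried through from step 2 gives the wrong triad, and half of the material is lost in the resolution of step 7, which itself depends on separable diastereomers. The reason is that iron-porphyrin carbenes prefer terminal, conjugated alkenes. Fallback, setting out from 7 and returning at 12 as a single enantiomer, so that step 7 needs no separation: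
- Horner–Wadsworth–Emmons reaction of 7 with triethyl phosphonoacetate gives ethyl (E)-3-[4-(TIPSO)phenyl]prop-2-enoate F7, and i-Bu2AlH gives (E)-3-[4-(TIPSO)phenyl]prop-2-en-1-ol F8.
- 4-Iodobenzene-1,3-diol is pivaloylated to 4-iodo-1,3-phenylene bis(2,2-dimethylpropanoate) F9.
- F8 is cyclopropanated with the gem-dizinc carbenoid from EtZnI and CHI3 under control of the butylboronate of N,N,N',N'-tetramethyltartramide (enantioselective Simmons–Smith-type reaction). The cyclopropylzinc, held cis to the zinc alkoxide, is transferred to boron and coupled with F9 (Suzuki–Miyaura, Pd(OAc)2/PPh3, K3PO4) to give [(1R,2S,3S)-2-[2,4-bis(PivO)phenyl]-3-[4-(TIPSO)phenyl]cyclopropyl]methanol F10.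
- Dess–Martin oxidation gives the carbaldehyde F11, Wittig reaction with Ph3P=CHOMe gives the enol ether F12, and mild aqueous acid gives 12, which is oxidised as in step 6.

The cis relation here comes from zinc chelation and the absolute configuration from the ligand; the cost is four more steps and a base-sensitive coupling.

Step 15. Most likely to go wrong: the hindered aryllithium deprotonates the lactone at C3 instead of adding, after which O1 is lost by beta-elimination or C3 epimerises; the lactolate collapses and a second addition follows; the ortho silyl group of 25 migrates from oxygen to carbon on warming. The reason is a hindered nucleophile meeting a hindered, enolisable carbonyl. Fallback, setting out from 22 and returning at 28: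
- MeNH(OMe)·HCl and Me3Al open 22 to the N-methoxy-N-methylamide F13 (Weinreb amide formation, non-basic).
- Et3SiOTf and 2,6-lutidine cap the C7 hydroxyl as the triethylsilyl ether F14.
- 25 adds once to the less acidic amide to give the C7-silylated ketone F15.
- The conditions of step 16 remove all silyl groups and give 28.

Step 12. Most likely to go wrong: loss of the triisopropylsilyl group under the methanolysis, after which the para-phenoxide expels the lactone carboxylate and C7 is scrambled or captured by solvent; epimerisation at C3 or beta-elimination of O1 while the lactone is open as its methyl ester. The reason is that aryl pivalates need hours of base. Fallback, setting out from 20 and returning at 28, without protecting-group exchange: excess 25 is added to 20 at −78 to −40 °C. The aryllithium opens the lactone and, as organolithium reagents do with pivalates, cleaves the three aryl esters, giving the ketone with three free phenols F16, which goes directly into step 16.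

Step 10. Most likely to go wrong: partial hydrolysis of aryl pivalates alongside the thioimide, and retro-aldol cleavage under hydroxide. The reason is that aryl esters are themselves activated esters. Fallback, setting out from 17 and returning at 18: imidazole-promoted transesterification of 17 with prop-2-en-1-ol gives the allyl ester F17, which Pd(PPh3)4 (zerovalent palladium) and PhSiH3 deallylate under neutral conditions to 18.

Further compounds

F1 | step 11 | 1,4-bis[2,4-bis(TBSO)phenyl]butane-1,4-dione | O=C(CCC(=O)c1ccc(O[Si](C)(C)C(C)(C)C)cc1O[Si](C)(C)C(C)(C)C)c1ccc(O[Si](C)(C)C(C)(C)C)cc1O[Si](C)(C)C(C)(C)C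
F2 | step 11 | 4-(TBSO)benzaldehyde | O=Cc1ccc(O[Si](C)(C)C(C)(C)C)cc1
F3 | step 11 | (2R)-1,4-bis[2,4-bis(TBSO)phenyl]-2-[(R)-hydroxy{4-(TBSO)phenyl}methyl]butane-1,4-dione | O=C(c1ccc(O[Si](C)(C)C(C)(C)C)cc1O[Si](C)(C)C(C)(C)C)C[C@H]([C@@H](O)c1ccc(O[Si](C)(C)C(C)(C)C)cc1)C(=O)c1ccc(O[Si](C)(C)C(C)(C)C)cc1O[Si](C)(C)C(C)(C)C
F4 | step 11 | (2R)-1,4-bis[2,4-bis(TBSO)phenyl]-2-[(R)-{4-(TBSO)phenyl}(TESO)methyl]butane-1,4-dione | O=C(c1ccc(O[Si](C)(C)C(C)(C)C)cc1O[Si](C)(C)C(C)(C)C)C[C@H]([C@@H](O[Si](CC)(CC)CC)c1ccc(O[Si](C)(C)C(C)(C)C)cc1)C(=O)c1ccc(O[Si](C)(C)C(C)(C)C)cc1O[Si](C)(C)C(C)(C)C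
F5 | step 11 | (2R,3R)-1,4-bis[2,4-bis(TBSO)phenyl]-2-[(R)-hydroxy{4-(TBSO)phenyl}methyl]-3-[(R)-{4-(TBSO)phenyl}(TESO)methyl]butane-1,4-dione | O=C(c1ccc(O[Si](C)(C)C(C)(C)C)cc1O[Si](C)(C)C(C)(C)C)[C@@H]([C@@H](O)c1ccc(O[Si](C)(C)C(C)(C)C)cc1)[C@H]([C@@H](O[Si](CC)(CC)CC)c1ccc(O[Si](C)(C)C(C)(C)C)cc1)C(=O)c1ccc(O[Si](C)(C)C(C)(C)C)cc1O[Si](C)(C)C(C)(C)C
F6 | step 11 | all-TBS analogue of 27 with C7 as triethylsilyl ether: [(2R,3R,4S,5R)-5-[2,4-bis(TBSO)phenyl]-2-[4-(TBSO)phenyl]-4-[(R)-{4-(TBSO)phenyl}(TESO)methyl]oxolan-3-yl][2,4-bis(TBSO)phenyl]methanone | O=C(c1ccc(O[Si](C)(C)C(C)(C)C)cc1O[Si](C)(C)C(C)(C)C)[C@@H]1[C@H]([C@@H](O[Si](CC)(CC)CC)c2ccc(O[Si](C)(C)C(C)(C)C)cc2)[C@H](c2ccc(O[Si](C)(C)C(C)(C)C)cc2O[Si](C)(C)C(C)(C)C)O[C@H]1c1ccc(O[Si](C)(C)C(C)(C)C)cc1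
F7 | step 5 | ethyl (E)-3-[4-(TIPSO)phenyl]prop-2-enoate | CCOC(=O)/C=C/c1ccc(O[Si](C(C)C)(C(C)C)C(C)C)cc1
F8 | step 5 | (E)-3-[4-(TIPSO)phenyl]prop-2-en-1-ol | OC/C=C/c1ccc(O[Si](C(C)C)(C(C)C)C(C)C)cc1
F9 | step 5 | 4-iodo-1,3-phenylene bis(2,2-dimethylpropanoate) | Ic1ccc(OC(=O)C(C)(C)C)cc1OC(=O)C(C)(C)C
F10 | step 5 | [(1R,2S,3S)-2-[2,4-bis(PivO)phenyl]-3-[4-(TIPSO)phenyl]cyclopropyl]methanol | OC[C@H]1[C@@H](c2ccc(OC(=O)C(C)(C)C)cc2OC(=O)C(C)(C)C)[C@@H]1c1ccc(O[Si](C(C)C)(C(C)C)C(C)C)cc1
F11 | step 5 | (1R,2S,3S)-2-[2,4-bis(PivO)phenyl]-3-[4-(TIPSO)phenyl]cyclopropane-1-carbaldehyde | O=C[C@H]1[C@@H](c2ccc(OC(=O)C(C)(C)C)cc2OC(=O)C(C)(C)C)[C@@H]1c1ccc(O[Si](C(C)C)(C(C)C)C(C)C)cc1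
F12 | step 5 | 4-[(1R,2R,3R)-2-(2-methoxyethenyl)-3-{4-(TIPSO)phenyl}cyclopropyl]-1,3-phenylene bis(2,2-dimethylpropanoate), E/Z mixture | COC=C[C@H]1[C@@H](c2ccc(OC(=O)C(C)(C)C)cc2OC(=O)C(C)(C)C)[C@@H]1c1ccc(O[Si](C(C)C)(C(C)C)C(C)C)cc1
F13 | step 15 | (2R,3R,4R,5R)-5-[2,4-bis(TBSO)phenyl]-2-[4-(TBSO)phenyl]-4-[(R)-hydroxy{4-(TIPSO)phenyl}methyl]-N-methoxy-N-methyloxolane-3-carboxamide | CON(C)C(=O)[C@@H]1[C@H]([C@@H](O)c2ccc(O[Si](C(C)C)(C(C)C)C(C)C)cc2)[C@H](c2ccc(O[Si](C)(C)C(C)(C)C)cc2O[Si](C)(C)C(C)(C)C)O[C@H]1c1ccc(O[Si](C)(C)C(C)(C)C)cc1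
F14 | step 15 | C7 triethylsilyl ether of F13 | CON(C)C(=O)[C@@H]1[C@H]([C@@H](O[Si](CC)(CC)CC)c2ccc(O[Si](C(C)C)(C(C)C)C(C)C)cc2)[C@H](c2ccc(O[Si](C)(C)C(C)(C)C)cc2O[Si](C)(C)C(C)(C)C)O[C@H]1c1ccc(O[Si](C)(C)C(C)(C)C)cc1
F15 | step 15 | C7 triethylsilyl ether of 27 | O=C(c1ccc(O[Si](C)(C)C(C)(C)C)cc1O[Si](C)(C)C(C)(C)C)[C@@H]1[C@H]([C@@H](O[Si](CC)(CC)CC)c2ccc(O[Si](C(C)C)(C(C)C)C(C)C)cc2)[C@H](c2ccc(O[Si](C)(C)C(C)(C)C)cc2O[Si](C)(C)C(C)(C)C)O[C@H]1c1ccc(O[Si](C)(C)C(C)(C)C)cc1
F16 | step 12 | [(2R,3R,4R,5R)-5-(2,4-dihydroxyphenyl)-2-(4-hydroxyphenyl)-4-[(R)-hydroxy{4-(TIPSO)phenyl}methyl]oxolan-3-yl][2,4-bis(TBSO)phenyl]methanone | O=C(c1ccc(O[Si](C)(C)C(C)(C)C)cc1O[Si](C)(C)C(C)(C)C)[C@@H]1[C@H]([C@@H](O)c2ccc(O[Si](C(C)C)(C(C)C)C(C)C)cc2)[C@H](c2ccc(O)cc2O)O[C@H]1c1ccc(O)cc1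
F17 | step 10 | prop-2-en-1-yl (2R,3R)-2-[(1R,2R,3R)-2-[2,4-bis(PivO)phenyl]-3-[4-(TIPSO)phenyl]cyclopropyl]-3-hydroxy-3-[4-(PivO)phenyl]propanoate | C=CCOC(=O)[C@@H]([C@@H](O)c1ccc(OC(=O)C(C)(C)C)cc1)[C@H]1[C@@H](c2ccc(OC(=O)C(C)(C)C)cc2OC(=O)C(C)(C)C)[C@@H]1c1ccc(O[Si](C(C)C)(C(C)C)C(C)C)cc1
A1 | alternative 1 | 1,4-bis[2,4-bis(prop-2-en-1-yloxy)phenyl]butane-1,4-dione | C=CCOc1ccc(C(=O)CCC(=O)c2ccc(OCC=C)cc2OCC=C)c(OCC=C)c1
A2 | alternative 1 | (2R,3R)-1,4-bis[2,4-bis(prop-2-en-1-yloxy)phenyl]-2,3-bis[(R)-hydroxy{4-(prop-2-en-1-yloxy)phenyl}methyl]butane-1,4-dione | O=C(c1ccc(OCC=C)cc1OCC=C)[C@@H]([C@@H](O)c1ccc(OCC=C)cc1)[C@H]([C@@H](O)c1ccc(OCC=C)cc1)C(=O)c1ccc(OCC=C)cc1OCC=C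
A3 | alternative 2 | 3-diazo-7-(TBSO)chromane-2,4-dione | O=C1Oc2cc(O[Si](C)(C)C(C)(C)C)ccc2C(=O)C1=[N+]=[N-]
A4 | alternative 2 | (R,E)-1-[2,4-bis(TBSO)phenyl]-3-[4-(TBSO)phenyl]prop-2-en-1-yl triethylsilyl ether | CC[Si](CC)(CC)O[C@H](/C=C/c1ccc(O[Si](C)(C)C(C)(C)C)cc1)c1ccc(O[Si](C)(C)C(C)(C)C)cc1O[Si](C)(C)C(C)(C)C
A5 | alternative 2 | trans-2-[4-(TBSO)phenyl]-3-[(R)-{2,4-bis(TBSO)phenyl}(TESO)methyl]-7-(TBSO)-2,3-dihydrofuro[3,2-c]chromen-4-one | O=C1Oc2cc(O[Si](C)(C)C(C)(C)C)ccc2C2=C1[C@@H]([C@@H](O[Si](CC)(CC)CC)c1ccc(O[Si](C)(C)C(C)(C)C)cc1O[Si](C)(C)C(C)(C)C)[C@H](c1ccc(O[Si](C)(C)C(C)(C)C)cc1)O2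
A6 | alternative 3 | (R)-5-[4-(TBSO)phenyl]furan-2(5H)-one | O=C1C=C[C@H](c2ccc(O[Si](C)(C)C(C)(C)C)cc2)O1
A7 | alternative 3 | (3R,3aS,4R,6R,6aR)-4-[2,4-bis(PivO)phenyl]-3,6-bis[4-(TBSO)phenyl]tetrahydro-1H,3H-furo[3,4-c]furan-1-one | O=C1O[C@@H](c2ccc(O[Si](C)(C)C(C)(C)C)cc2)[C@@H]2[C@H](c3ccc(OC(=O)C(C)(C)C)cc3OC(=O)C(C)(C)C)O[C@@H](c3ccc(O[Si](C)(C)C(C)(C)C)cc3)[C@H]12
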